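Ring A is a hexasubstituted benzene in which, counting from the butanoyl-bearing carbon as ring A carbon 1, carbons 2, 4 and 6 carry oxygen (OH, OMe, OH) and carbons 1, 3 and 5 carry carbon. A Danheiser benzannulation exploits this alternation: it forms the bonds between carbons 2 and 3 and between carbons 4 and 5 and closes ring A in one operation. The precursor pair is 2-(methoxymethyl)-3-(propan-2-yloxy)cyclobut-2-en-1-one, which supplies carbons 1, 2, 5 and 6 with the CH2O handle, and 1-methoxyprop-1-yne, which supplies carbons 3 and 4. The oxygens arrive differentiated; lithiation then installs the butanoyl group and the benzylic ether alkylates acetylfilicinic acid, which becomes ring B.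

Key step: step 4

Remark on numbering: ring A positions are counted from the butanoyl-bearing carbon as position 1, so that positions 2 and 6 carry OH, position 3 the methyl group, position 4 the methoxy group and position 5 the CH2 link to ring B.

Remark on the structure: the target has no stereocentre, and ring B is an enolised β-triketone, so the tautomer written in the SMILES is taken as equivalent to the others.

Remark on the design: a benzylic C–O bond flanked by three ring oxygens ionises under any Lewis acid, so the acyl group is introduced by lithiation and the handle is carried as a robust methyl ether. The oxygen on position 6 is carried as a secondary alkyl ether because that can be cleaved beside the hindered methyl ether on position 4.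

Step 1
Reactants: 1 trichloroethylene; 2 propan-2-ol
Product: 6 3-methoxy-1-(propan-2-yloxy)prop-1-yne, via dichlorovinyl ether 3 (not isolated), via chloroalkyne 4 (not isolated), via lithium alkynide 5 (not isolated)
Conditions: KH, THF, 0 °C, then 1 at −50 °C → rt; n-BuLi (2.4 equiv), −78 → −40 °C; MOMCl, −78 °C → rt; aq. NaHCO3 work-up
Reagents that add atoms: chloromethyl methyl ether, COCCl
Why: Alkoxide addition to dichloroacetylene formed from trichloroethylene gives the (E)-dichlorovinyl ether, n-BuLi then effects dehydrochlorination and chlorine–lithium exchange to the lithium alkoxyacetylide, and this is C-alkylated by the reactive α-chloro ether (one-pot ynol ether synthesis followed by acetylide alkylation).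

Step 2
Reactants: 6 3-methoxy-1-(propan-2-yloxy)prop-1-yne; 7 acetyl chloride
Product: 9 2-(methoxymethyl)-3-(propan-2-yloxy)cyclobut-2-en-1-one, via ketene 8 (not isolated)
Conditions: 7 added slowly to 6 and Et3N, Et2O, 0 °C → rt
Reagents that add atoms: none
Why: Ketene–alkyne [2+2] cycloaddition, in which the ynol ether carbon carrying the CH2OMe group is the nucleophilic terminus and bonds to the ketene carbonyl carbon, so that the alkoxy group ends on carbon 3 and the CH2OMe group on carbon 2 of the cyclobutenone.

Step 3
Reactants: 10 2-chloro-1,1-dimethoxyethane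
Product: 12 1-methoxyprop-1-yne, via sodium methoxyethynide 11 (not isolated)
Conditions: NaNH2 (3 equiv), liquid NH3, −33 °C; MeI, −40 °C; NH4Cl; extraction into cold toluene and use of the dried solution
Reagents that add atoms: iodomethane, CI
Why: Twofold elimination (methanol, then HCl) from the α-chloro acetal with NaNH2 gives the sodium alkoxyacetylide, which is methylated at carbon in liquid ammonia (acetylide alkylation).

Step 4
Reactants: 9 2-(methoxymethyl)-3-(propan-2-yloxy)cyclobut-2-en-1-one; 12 1-methoxyprop-1-yne
Product: 17 3-methoxy-4-(methoxymethyl)-2-methyl-5-(propan-2-yloxy)phenol, via vinylketene 13 (not isolated), via vinylcyclobutenone 14 (not isolated), via dienylketene 15 (not isolated), via cyclohexadienone 16 (not isolated)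
Conditions: 12 (3 equiv), toluene, sealed tube, 110 → 140 °C; then K2CO3, MeOH, rt (cleaves any aryl ester formed from the phenol and a ketene)
Reagents that add atoms: none
Why: Danheiser benzannulation: thermal 4π electrocyclic opening of 9 gives vinylketene 13, which adds ynol ether 12 in a [2+2] cycloaddition to give 14; 4π opening of 14 gives dienylketene 15, and 6π electrocyclisation followed by tautomerisation of dienone 16 gives the phenol. The closest known reaction type is the benzannulation of cyclobutenones with alkynyl ethers, and the electrocyclic opening of alkoxy-substituted cyclobutenones to vinylketenes is itself established for squarate-derived cyclobutenones. Ring A is closed by the disrotatory 6π electrocyclisation, which makes the sigma bond between ring A positions 1 and 2 after the bonds between positions 2 and 3 and between positions 4 and 5 have been formed in the [2+2] step. No stereocentre remains, because the quaternary carbon of 14 is lost on ring opening and aromatisation. The one selectivity needed is the orientation of the [2+2] step, fixed by the polarisation of 12: its methyl-bearing carbon is nucleophilic and attacks the ketene carbonyl carbon, which puts methyl on position 3 next to the phenol carbon (position 2) and OMe on position 4 next to position 5. Only the dienylketene isomer with ketene and vinyl groups cis can cyclise, and reversible opening of 14 should funnel material through it.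

Step 5
Reactants: 17 3-methoxy-4-(methoxymethyl)-2-methyl-5-(propan-2-yloxy)phenol
Product: 18 3-methoxy-1-(methoxymethoxy)-4-(methoxymethyl)-2-methyl-5-(propan-2-yloxy)benzene
Conditions: MOMCl, i-Pr2NEt, CH2Cl2, 0 °C → rt
Reagents that add atoms: chloromethyl methyl ether, COCCl
Why: O-Alkylation of the phenol with an α-chloro ether under amine base (MOM protection) turns the oxygen on position 2 into a strong directing group for metalation, and the benzylic ether is inert to base.

Step 6
Reactants: 18 3-methoxy-1-(methoxymethoxy)-4-(methoxymethyl)-2-methyl-5-(propan-2-yloxy)benzene; 19 N-methoxy-N-methylbutanamide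
Product: 21 1-[4-methoxy-2-(methoxymethoxy)-5-(methoxymethyl)-3-methyl-6-(propan-2-yloxy)phenyl]butan-1-one, via aryllithium 20 (not isolated)
Conditions: n-BuLi (1.1 equiv), THF, 0 °C; then 19, −78 °C → rt; aq. NH4Cl
Reagents that add atoms: none
Why: Directed ortho-metalation at position 1, the only ring hydrogen, which lies between the OMOM and O-isopropyl groups, followed by acylation of the aryllithium with the Weinreb amide, whose chelated tetrahedral adduct prevents over-addition (Weinreb ketone synthesis); no Lewis acid meets the acid-labile benzylic ether.

Step 7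
Reactants: 21 1-[4-methoxy-2-(methoxymethoxy)-5-(methoxymethyl)-3-methyl-6-(propan-2-yloxy)phenyl]butan-1-one
Product: 23 1-[2,6-dihydroxy-4-methoxy-3-(methoxymethyl)-5-methylphenyl]butan-1-one, via benzylic chloride 22 (not isolated)
Conditions: BCl3 (4 equiv), CH2Cl2, −78 → 0 °C; then MeOH, −78 °C → rt
Reagents that add atoms: methanol, CO
Why: Lewis-acid ether cleavage, in which BCl3 removes the MOM acetal and the secondary isopropyl ether (cleaved far more readily than a methyl aryl ether) while the methyl ether on position 4 is kept; the benzylic ether is exchanged to chloride 22 in the flask and the methanol quench restores it by solvolysis, the fully substituted ring offering the benzylic cation no carbon nucleophile.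

Step 8
Reactants: 24 2,4,6-trihydroxyacetophenone
Product: 25 2-acetyl-3,5-dihydroxy-4,4-dimethylcyclohexa-2,5-dien-1-one (acetylfilicinic acid)
Conditions: NaOMe (3 equiv), MeI (2 equiv), MeOH, 0 °C → rt; acid work-up and chromatography
Reagents that add atoms: iodomethane, CI
Why: Twofold C-methylation of the acylphloroglucinol polyanion at one ring carbon (dearomatising alkylation) gives the gem-dimethyl enolised triketone, which keeps a single nucleophilic CH; no stereocentre is formed.

Step 9
Reactants: 23 1-[2,6-dihydroxy-4-methoxy-3-(methoxymethyl)-5-methylphenyl]butan-1-one; 25 2-acetyl-3,5-dihydroxy-4,4-dimethylcyclohexa-2,5-dien-1-one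
Product: 27 2-acetyl-6-[(3-butanoyl-2,4-dihydroxy-6-methoxy-5-methylphenyl)methyl]-3,5-dihydroxy-4,4-dimethylcyclohexa-2,5-dien-1-one (CNP0414731.0), via quinone methide 26 (not isolated)
Conditions: p-TsOH·H2O (cat.), 25 (1.2 equiv), MeCN, 50 °C
Reagents that add atoms: none
Why: Acid-promoted loss of methanol from the ortho-hydroxybenzyl ether gives ortho-quinone methide 26 (or its protonated benzylic cation), which is captured at the only CH of the enolised triketone 25 in a Michael-type Friedel–Crafts alkylation; each partner has one reactive carbon, so neither self-condensation nor regioisomers are possible, and no stereocentre is formed.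

Compound list
1 | trichloroethylene | ClC=C(Cl)Cl | starting material
2 | propan-2-ol | CC(C)O | starting material
3 | (E)-1,2-dichloro-1-(propan-2-yloxy)ethene | CC(C)O/C(Cl)=C\Cl | intermediate
4 | 1-chloro-2-(propan-2-yloxy)ethyne | CC(C)OC#CCl | intermediate
5 | lithium 2-(propan-2-yloxy)ethyn-1-ide | CC(C)OC#C[Li] | intermediate
6 | 3-methoxy-1-(propan-2-yloxy)prop-1-yne | COCC#COC(C)C | intermediate
7 | acetyl chloride | CC(Cl)=O | starting material
8 | ketene (ethenone) | C=C=O | intermediate
9 | 2-(methoxymethyl)-3-(propan-2-yloxy)cyclobut-2-en-1-one | COCC1=C(OC(C)C)CC1=O | intermediate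
10 | 2-chloro-1,1-dimethoxyethane | COC(CCl)OC | starting material
11 | sodium 2-methoxyethyn-1-ide | COC#C[Na] | intermediate
12 | 1-methoxyprop-1-yne | CC#COC | intermediate
13 | 2-(methoxymethyl)-3-(propan-2-yloxy)buta-1,3-dien-1-one | C=C(OC(C)C)C(COC)=C=O | intermediate
14 | 3-methoxy-4-(methoxymethyl)-2-methyl-4-[1-(propan-2-yloxy)ethenyl]cyclobut-2-en-1-one (racemic) | COCC1(C(=C)OC(C)C)C(OC)=C(C)C1=O | intermediate
15 | (3E)-3-methoxy-4-(methoxymethyl)-2-methyl-5-(propan-2-yloxy)hexa-1,3,5-trien-1-one | O=C=C(C)/C(OC)=C(COC)\C(=C)OC(C)C | intermediate
16 | 3-methoxy-4-(methoxymethyl)-2-methyl-5-(propan-2-yloxy)cyclohexa-2,4-dien-1-one | O=C1CC(OC(C)C)=C(COC)C(OC)=C1C | intermediate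
17 | 3-methoxy-4-(methoxymethyl)-2-methyl-5-(propan-2-yloxy)phenol | COCc1c(OC(C)C)cc(O)c(C)c1OC | intermediate
18 | 3-methoxy-1-(methoxymethoxy)-4-(methoxymethyl)-2-methyl-5-(propan-2-yloxy)benzene | COCOc1cc(OC(C)C)c(COC)c(OC)c1C | intermediate
19 | N-methoxy-N-methylbutanamide | CCCC(=O)N(C)OC | starting material
20 | [4-methoxy-2-(methoxymethoxy)-5-(methoxymethyl)-3-methyl-6-(propan-2-yloxy)phenyl]lithium | [Li]c1c(OCOC)c(C)c(OC)c(COC)c1OC(C)C | intermediate
21 | 1-[4-methoxy-2-(methoxymethoxy)-5-(methoxymethyl)-3-methyl-6-(propan-2-yloxy)phenyl]butan-1-one | CCCC(=O)c1c(OCOC)c(C)c(OC)c(COC)c1OC(C)C | intermediate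
22 | 1-[3-(chloromethyl)-2,6-dihydroxy-4-methoxy-5-methylphenyl]butan-1-one (held in the flask as its boron aryloxides) | CCCC(=O)c1c(O)c(C)c(OC)c(CCl)c1O | intermediate
23 | 1-[2,6-dihydroxy-4-methoxy-3-(methoxymethyl)-5-methylphenyl]butan-1-one | CCCC(=O)c1c(O)c(C)c(OC)c(COC)c1O | intermediate
24 | 2,4,6-trihydroxyacetophenone | CC(=O)c1c(O)cc(O)cc1O | starting material
25 | 2-acetyl-3,5-dihydroxy-4,4-dimethylcyclohexa-2,5-dien-1-one (acetylfilicinic acid) | CC(=O)C1=C(O)C(C)(C)C(O)=CC1=O | intermediate
26 | 6-butanoyl-5-hydroxy-3-methoxy-4-methyl-2-methylidenecyclohexa-3,5-dien-1-one | CCCC(=O)C1=C(O)C(C)=C(OC)C(=C)C1=O | intermediate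
27 | 2-acetyl-6-[(3-butanoyl-2,4-dihydroxy-6-methoxy-5-methylphenyl)methyl]-3,5-dihydroxy-4,4-dimethylcyclohexa-2,5-dien-1-one | CCCC(=O)c1c(O)c(C)c(OC)c(CC2=C(O)C(C)(C)C(O)=C(C(C)=O)C2=O)c1O | target

Total step count: 9. Longest linear sequence: 7 steps (steps 1, 2, 4, 5, 6, 7, 9).

Steps most likely to fail

1. Step 4 (benzannulation). The vinylogous-ester cyclobutenone may resist electrocyclic opening at accessible temperatures, or the electron-rich vinylketene may dimerise faster than it adds the ynol ether. The fallback exchanges the two halves of ring A between the partners, so that the bonds between positions 1 and 2 and between positions 5 and 6 are formed instead and the cyclobutenone carries a ring-opening-accelerating 4-methyl group. It sets out from sodium methoxyethynide 11 and lithium alkynide 5. After the ammonia is replaced by THF, 11 is alkylated with chloromethyl methyl ether to give 1,3-dimethoxyprop-1-yne F1. [2+2] cycloaddition of F1 with methylketene F2 (propanoyl chloride, Et3N, Et2O) gives 3-methoxy-2-(methoxymethyl)-4-methylcyclobut-2-en-1-one F3. Lithium alkynide 5 is protonated with aqueous NH4Cl to (propan-2-yloxy)ethyne F4. Heating F3 with excess F4 in toluene at 80 °C, a temperature kept low to limit thermal loss of the secondary-alkyl ynol ether, should then give the phenol by the same pericyclic cascade. The terminal (nucleophilic) alkyne carbon bonds to the ketene carbonyl carbon, so that position 1 carries hydrogen. The fallback comes back to the route at phenol 17.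

2. Step 2 (ketene cycloaddition). Ketene made in the flask may be lost to dimerisation, or the ynol ether may be acylated by the acylammonium salt before cycloaddition. The fallback uses a more electrophilic ketene and sets out from ynol ether 6. Treatment with trichloroacetyl chloride and Zn–Cu couple in Et2O/DME generates dichloroketene F5, which should add to 6 with the same orientation to give 4,4-dichloro-2-(methoxymethyl)-3-(propan-2-yloxy)cyclobut-2-en-1-one F6. Reductive dechlorination with Zn dust, AcOH and TMEDA in EtOH comes back to the route at cyclobutenone 9.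

3. Step 7 (BCl3 deprotection). The hindered methyl ether on position 4 may be lost competitively, or material may oligomerise through the benzylic cation during the Lewis acid treatment and quench. The fallback changes the order so that the Lewis acid never meets a benzylic ether, and sets out from ketone 21. Catalytic HCl in MeOH at 40 °C removes only the MOM group and gives 1-[2-hydroxy-4-methoxy-5-(methoxymethyl)-3-methyl-6-(propan-2-yloxy)phenyl]butan-1-one F7. Acid-catalysed alkylation of acetylfilicinic acid 25 with F7 (p-TsOH·H2O, MeCN, 50 °C), now through the para-quinone methide, gives 2-acetyl-6-{[3-butanoyl-4-hydroxy-6-methoxy-5-methyl-2-(propan-2-yloxy)phenyl]methyl}-3,5-dihydroxy-4,4-dimethylcyclohexa-2,5-dien-1-one F8. Cleavage of the isopropyl ether with BCl3 in CH2Cl2 at −78 °C, followed by a methanol quench, comes back to the route at target 27.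

Further compounds
F1 | step 4 | 1,3-dimethoxyprop-1-yne | COCC#COC
F2 | step 4 | methylketene (prop-1-en-1-one) | CC=C=O
F3 | step 4 | 3-methoxy-2-(methoxymethyl)-4-methylcyclobut-2-en-1-one (racemic) | COCC1=C(OC)C(C)C1=O
F4 | step 4 | (propan-2-yloxy)ethyne | CC(C)OC#C
F5 | step 2 | dichloroketene | ClC(Cl)=C=O
F6 | step 2 | 4,4-dichloro-2-(methoxymethyl)-3-(propan-2-yloxy)cyclobut-2-en-1-one | COCC1=C(OC(C)C)C(Cl)(Cl)C1=O
F7 | step 7 | 1-[2-hydroxy-4-methoxy-5-(methoxymethyl)-3-methyl-6-(propan-2-yloxy)phenyl]butan-1-one | CCCC(=O)c1c(O)c(C)c(OC)c(COC)c1OC(C)C
F8 | step 7 | 2-acetyl-6-{[3-butanoyl-4-hydroxy-6-methoxy-5-methyl-2-(propan-2-yloxy)phenyl]methyl}-3,5-dihydroxy-4,4-dimethylcyclohexa-2,5-dien-1-one | CCCC(=O)c1c(O)c(C)c(OC)c(CC2=C(O)C(C)(C)C(O)=C(C(C)=O)C2=O)c1OC(C)C
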